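The pitfall in a slow fall of substrate is that a short stretch of curve can pass for straight or for bent, so two chemists can read the same runs and still part at 25 min.

common to all: substrate 0.020 M

| run | coupling partner | initiator | remark | time |
|---|---|---|---|---|
| Monday's | 2.5 equiv | 5 mol% | run made earlier |  |
| Saturday's | 2.5 equiv | 7.5 mol% | run made earlier |  |
| flask | 2.50 equiv | 10 mol% |  | 25 min |

| run | time / min | substrate / % | product / % |
|---|---|---|---|
| Monday's | 1.50 | 97.8 | 0.6 |
| Monday's | 2.50 | 95.8 | 2.3 |
| Monday's | 4.00 | 94.2 | 3.7 |
| Monday's | 8.00 | 88.4 | 6.7 |
| Monday's | 12.0 | 83.5 | 9.1 |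
| Monday's | 20.0 | 74.3 | 15.2 |
| Saturday's | 1.50 | 97.5 | 1.2 |
| Saturday's | 2.50 | 95.5 | 2.6 |
| Saturday's | 4.00 | 92.6 | 3.9 |
| Saturday's | 8.00 | 85.9 | 8.5 |
| Saturday's | 12.0 | 80.2 | 12.1 |
| Saturday's | 20.0 | 68.7 | 19.2 |

(standard deviation of a reading: 0.3 percentage points)

* why nothing more happens at 25 min, or that something still does (it is still moving / all of the substrate has reacted / the coupling partner has run out first)
* part of the substrate gone at 25 min
* the product standing at 25 min, as a percentage of the substrate charged

- the reaction counts as stopped when no species that holds the substrate changes by six tenths of a point or more over the second half of the time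
- what has gone from substrate into another species counts as reacted, even if it can come back

Both chemists begin with the same reading. By 20.0 min, Monday's flask had lost 25.7% of its charge and Saturday's flask 31.3%, so raising the loading from 5 mol% to 7.5 mol% raised the loss by a factor of only 1.22. Now divide each loss by the time and by the square root of the loading, taken as a fraction of the charge. Monday's flask gives 0.0575 min⁻¹ and Saturday's 0.0571 min⁻¹, and these nearly agree. This is the root loss: the fraction of the charge lost per minute, per root of the loading.

They part over time. The second chemist holds the root loss steady, which is a straight line, and this reckoning gives 45.5% for the flask at 10 mol%. His ground is that Monday's product, at one partner each, has taken 6.08% of the coupling partner, so he expects no slowing. The first chemist answers that Monday's flask lost 0.0145 min⁻¹ up to 8.00 min but 0.0118 min⁻¹ after it. His forecast says “The loss of substrate is first order” and gives 41.5% gone, within 38.5% to 44.5%, with 25% product, 22.5% to 27.5%, and it is still moving.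

The simulation ran this scheme:

    substrate + second chain carrier → by-product + first chain carrier (k = 6.90 × 10⁵ L mol⁻¹ s⁻¹)
    initiator → 2 initiating radical (k = 2.20 × 10⁻⁴ s⁻¹)
    2 first chain carrier → ended chains (k = 9.70 × 10⁸ L mol⁻¹ s⁻¹)
    coupling partner + first chain carrier → product + second chain carrier (k = 3800 L mol⁻¹ s⁻¹)
    substrate + initiating radical → capped initiator + first chain carrier (k = 5.30 × 10⁵ L mol⁻¹ s⁻¹)
    substrate + by-product ⇌ idle adduct, settled at all times (K = 69.0 L mol⁻¹)

The flask gives 43.7% gone and 26.5% product, and it is still moving, so the forecast stands. Its root loss is 0.0552 min⁻¹, less than Monday's, so the straight line overshot. Compared at equal times, the root rule carries: Monday's mean loss at 8.00 min and 12.0 min, scaled by the root of the loadings, gives 19.9%, and this flask read at 10 min gives 20.0%. The product in this flask bends too: it climbs 0.0112 min⁻¹ from 2.50 min to 12.5 min, and more slowly after that, at 0.00986 min⁻¹. The coupling partner's half-life by its chain step is 170 min, longer than the 25 min run, and 89% of it remains.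

The runs were generated by integration with made-up constants, noise included.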